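**Retrosynthetic overview**
- The lactone is made last. Its carbonyl C12 and both of its oxygens are taken out as CO2. In the five-membered ring C7–C8–O–C12–C11, a vinylic carbon (C11 of C11=C13) and a secondary carbinol carbon (C8) sit 1,3 to each other through C7. An alkenyl bromide at C11 and an epimeric mesylate at C8 (macrocycle 28) therefore allow a carboxylation/SN2 lactonisation that forms C11–C12 and O–C8 in one operation.
- The ten-membered carbocycle (C1–C10) is closed before the lactone, at C1–C2, by intramolecular B-alkyl Suzuki–Miyaura coupling of an E-iodoalkene (C1) with the borane made from the C2=C3 vinyl group.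
- C8 (deliberately epimeric) and the O6 side-chain ester come in one step from an Evans–Tishchenko reduction of β-hydroxy ketone 19 with side-chain aldehyde 24. C8–C9 comes from acylation of allyl sulfone 3 with Weinreb amide 16.
- C6/C7 come from an Evans syn-aldol of the 3-bromobut-3-enoyl imide 13 with dienal 9. The C4=C5 geometry comes from alkyne hydroalumination–iodination, the C1=C10 geometry from iodoalkene 1.
- Ring order: carbocycle (step 15), then γ-lactone (step 16). End game: silyl-to-acetate exchange and acetonide removal.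

Key step: step 16

Remark: germacrane numbering (ring C1–C10, lactone unit C11–C13, C14 methyl, C15 CH2O) is used for all intermediates; the target is read as (1(10)E,4E,6R,7R,8S,2'R), with C3 and C6 cis on the C4=C5 bond, and 1, 4, 7, 10, 11 and 20 are taken as catalogue compounds.

**Route**

Step 1
Reactants: 1 (E)-3-iodo-2-methylprop-2-en-1-ol
Product: 3 (E)-[(3-iodo-2-methylprop-2-en-1-yl)sulfonyl]benzene, via allylic mesylate 2 (not isolated)
Conditions: MsCl, Et3N, CH2Cl2, 0 °C; then PhSO2Na, DMF, 25 °C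
Reagents that add atoms: sodium benzenesulfinate, [Na+].[O-]S(=O)c1ccccc1; methanesulfonyl chloride, CS(=O)(=O)Cl (in 2 only)
Why: Mesylation followed by SN2 S-alkylation of benzenesulfinate at the primary allylic carbon should give the sulfone with the E-olefin untouched; no stereocentre is formed.

Step 2
Reactants: 4 4-[(tert-butyldimethylsilyl)oxy]but-2-yn-1-ol
Product: 6 (Z)-4-[(tert-butyldimethylsilyl)oxy]-3-iodobut-2-en-1-ol, via sodium alkenylaluminate 5 (not isolated)
Conditions: NaAlH2(OCH2CH2OMe)2, THF, 0 °C; then N-iodosuccinimide, −78 → 0 °C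
Reagents that add atoms: N-iodosuccinimide, O=C1CCC(=O)N1I; sodium bis(2-methoxyethoxy)aluminium dihydride, [Na+].COCCO[AlH2-]OCCOC (in 5 only)
Why: Hydroxyl-directed trans-hydroalumination of the propargylic alcohol places aluminium on the distal alkyne carbon in the cyclic aluminate 5, and iodinolysis with retention should give the Z-iodoalkene, which fixes the C4=C5 geometry (C6 and the later C3 cis).

Step 3
Reactants: 6 (Z)-4-[(tert-butyldimethylsilyl)oxy]-3-iodobut-2-en-1-ol, 7 potassium vinyltrifluoroborate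
Product: 8 (E)-3-{[(tert-butyldimethylsilyl)oxy]methyl}penta-2,4-dien-1-ol
Conditions: PdCl2(dppf) (5 mol %), Et3N, n-PrOH, 80 °C
Reagents that add atoms: none
Why: Suzuki–Miyaura coupling of the alkenyl iodide with the vinyltrifluoroborate proceeds with retention of olefin geometry and tolerates the free alcohol.

Step 4
Reactants: 8 (E)-3-{[(tert-butyldimethylsilyl)oxy]methyl}penta-2,4-dien-1-ol
Product: 9 (E)-3-{[(tert-butyldimethylsilyl)oxy]methyl}penta-2,4-dienal
Conditions: MnO2, CH2Cl2, 25 °C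
Reagents that add atoms: none
Why: MnO2 oxidises allylic alcohols selectively to the enal under neutral conditions, so over-oxidation and isomerisation of the trisubstituted olefin should not occur.

Step 5
Reactants: 10 3-bromobut-3-enoic acid, 11 (S)-4-benzyl-1,3-oxazolidin-2-one
Product: 13 (S)-4-benzyl-3-(3-bromobut-3-enoyl)-1,3-oxazolidin-2-one, via mixed pivalic anhydride 12 (not isolated)
Conditions: t-BuCOCl, Et3N, THF, −20 °C; then 11, LiCl, −20 → 25 °C
Reagents that add atoms: pivaloyl chloride, CC(C)(C)C(=O)Cl (in 12 only)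
Why: N-acylation of the oxazolidinone through the mixed anhydride with LiCl/Et3N activation is mild enough that the β,γ-double bond should not move into conjugation.

Step 6
Reactants: 13 (S)-4-benzyl-3-(3-bromobut-3-enoyl)-1,3-oxazolidin-2-one, 9 (E)-3-{[(tert-butyldimethylsilyl)oxy]methyl}penta-2,4-dienal
Product: 15 (S)-4-benzyl-3-[(2S,3R,4E)-2-(1-bromoethenyl)-5-{[(tert-butyldimethylsilyl)oxy]methyl}-3-hydroxyhepta-4,6-dienoyl]-1,3-oxazolidin-2-one, via boron enolate 14 (not isolated)
Conditions: Bu2BOTf, i-Pr2NEt, CH2Cl2, −78 → 0 °C; then 9, −78 → 0 °C; H2O2, MeOH, pH 7 buffer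
Reagents that add atoms: dibutylboron triflate, CCCCB(CCCC)OS(=O)(=O)C(F)(F)F (in 14 only)
Why: Evans syn-aldol reaction, in which the Z-boron enolate 14 reacts through a chair Zimmerman–Traxler transition state on the face opposite to the benzyl group and so sets C7 and C6 (syn, 6R) in one step; enals are good acceptors.

Step 7
Reactants: 15 syn-aldol imide
Product: 16 (2S,3R,4E)-2-(1-bromoethenyl)-5-{[(tert-butyldimethylsilyl)oxy]methyl}-3-hydroxy-N-methoxy-N-methylhepta-4,6-dienamide
Conditions: MeNH(OMe)·HCl, AlMe3, CH2Cl2, −20 → 0 °C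
Reagents that add atoms: N,O-dimethylhydroxylamine hydrochloride, CNOC.Cl
Why: Aluminium amide transamination of β-hydroxy N-acyloxazolidinones to Weinreb amides is assisted by the free hydroxyl and should not epimerise C7; the auxiliary is recovered.

Step 8
Reactants: 3 (E)-[(3-iodo-2-methylprop-2-en-1-yl)sulfonyl]benzene, 16 Weinreb amide
Product: 18 (1E,5S,6R,7E)-5-(1-bromoethenyl)-8-{[(tert-butyldimethylsilyl)oxy]methyl}-6-hydroxy-1-iodo-2-methyl-3-(phenylsulfonyl)deca-1,7,9-trien-4-one (C3 epimers), via lithiated sulfone 17 (not isolated)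
Conditions: 3 (2 equiv), LiN(SiMe3)2, THF, −78 °C; then 16 (pre-treated with i-PrMgCl, 1 equiv), −78 → −20 °C
Reagents that add atoms: lithium bis(trimethylsilyl)amide, [Li]N([Si](C)(C)C)[Si](C)(C)C (in 17 only)
Why: The α-sulfonyl allyl anion 17 acylates at its α-carbon (C9), which forms C8–C9 without allylic transposition, and the chelated tetrahedral intermediate of the Weinreb amide should prevent over-addition; the C9 centre is removed in the next step.

Step 9
Reactants: 18 β-keto sulfone
Product: 19 (1E,5S,6R,7E)-5-(1-bromoethenyl)-8-{[(tert-butyldimethylsilyl)oxy]methyl}-6-hydroxy-1-iodo-2-methyldeca-1,7,9-trien-4-one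
Conditions: SmI2, THF/MeOH, −78 °C
Reagents that add atoms: none
Why: Reductive desulfonylation of β-keto sulfones by SmI2 (electron transfer, loss of sulfinate, protonation of the samarium enolate at C9) should leave the alkenyl halides and the position of the C1=C10 olefin untouched at −78 °C.

Step 10
Reactants: 20 (S)-3-bromo-2-hydroxy-2-methylpropanoic acid
Product: 22 (R)-2,3-dihydroxy-2-methylpropanoic acid, via sodium glycidate 21 (not isolated)
Conditions: NaOH, H2O, 80 °C; then HCl to pH 2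
Reagents that add atoms: sodium hydroxide, [Na+].[OH-]
Why: Base closes the bromohydrin to glycidate 21, which hydroxide opens at the unhindered CH2 carbon, so the quaternary stereocentre is never touched (S becomes R only through the CIP priorities).

Step 11
Reactants: 22 (R)-2,3-dihydroxy-2-methylpropanoic acid
Product: 23 methyl (R)-2,2,4-trimethyl-1,3-dioxolane-4-carboxylate
Conditions: Me2C(OMe)2, MeOH, TsOH (cat.), 25 °C
Reagents that add atoms: 2,2-dimethoxypropane, COC(C)(C)OC; methanol, CO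
Why: Fischer esterification and acetonide formation run together under acid with 2,2-dimethoxypropane as water scavenger; the stereocentre is not involved.

Step 12
Reactants: 23 methyl (R)-2,2,4-trimethyl-1,3-dioxolane-4-carboxylate
Product: 24 (R)-2,2,4-trimethyl-1,3-dioxolane-4-carbaldehyde
Conditions: i-Bu2AlH, CH2Cl2, −78 °C
Reagents that add atoms: none
Why: Half-reduction of the ester by i-Bu2AlH at −78 °C stops at the aluminium hemiacetal, and the α-quaternary aldehyde cannot epimerise.

Step 13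
Reactants: 19 β-hydroxy ketone, 24 (R)-2,2,4-trimethyl-1,3-dioxolane-4-carbaldehyde
Product: 25 (1E,4R,5R,6R,7E)-5-(1-bromoethenyl)-8-{[(tert-butyldimethylsilyl)oxy]methyl}-4-hydroxy-1-iodo-2-methyldeca-1,7,9-trien-6-yl (4R)-2,2,4-trimethyl-1,3-dioxolane-4-carboxylate
Conditions: SmI2 (30 mol %), 24 (4 equiv), THF, −10 °C
Reagents that add atoms: none
Why: Evans–Tishchenko reduction, in which the O6 hemiacetal of 24 delivers hydride to the C8 ketone through a samarium-bound chair transition state; this should give the 1,3-anti diol monoester (new centre 8R), place the side-chain acyl group on O6 and leave O8 free.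

Step 14
Reactants: 25 anti-diol monoester
Product: 26 (1E,4R,5S,6R,7E)-5-(1-bromoethenyl)-8-{[(tert-butyldimethylsilyl)oxy]methyl}-1-iodo-2-methyl-4-[(methylsulfonyl)oxy]deca-1,7,9-trien-6-yl (4R)-2,2,4-trimethyl-1,3-dioxolane-4-carboxylate
Conditions: MsCl, Et3N, DMAP (cat.), CH2Cl2, 0 °C
Reagents that add atoms: methanesulfonyl chloride, CS(=O)(=O)Cl
Why: Sulfonylation of the only free hydroxyl proceeds with retention at C8 (the descriptor at C7 changes only through the CIP priorities).

Step 15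
Reactants: 26 acyclic mesylate
Product: 28 (1(10)E,4E,6R,7S,8R)-11-bromo-15-[(tert-butyldimethylsilyl)oxy]-8-[(methylsulfonyl)oxy]-12-norgermacra-1(10),4,11(13)-trien-6-yl (4R)-2,2,4-trimethyl-1,3-dioxolane-4-carboxylate, via alkylborane 27 (not isolated)
Conditions: 9-BBN, THF, 0 → 25 °C; then slow addition to PdCl2(dppf) (15 mol %), AsPh3, K3PO4, DMF/THF/H2O, 25 °C, 2 mM
Reagents that add atoms: 9-borabicyclo[3.3.1]nonane, B1C2CCCC1CCC2 (in 27 only)
Why: 9-BBN should hydroborate only the terminal C2=C3 bond of the diene (anti-Markovnikov; the halogenated alkenes are deactivated), and the intramolecular B-alkyl Suzuki–Miyaura coupling with the C1 alkenyl iodide under high dilution should close the ten-membered ring with retention of the E-geometry, since oxidative addition to C–I is far faster than to C–Br.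

Step 16
Reactants: 28 macrocyclic bromo mesylate, 29 carbon dioxide
Product: 31 (1(10)E,4E,6R,7R,8S)-15-[(tert-butyldimethylsilyl)oxy]-6-{[(4R)-2,2,4-trimethyl-1,3-dioxolane-4-carbonyl]oxy}germacra-1(10),4,11(13)-trien-12,8-olide, via alkenyl carboxylate 30 (not isolated)
Conditions: CO2 (1 atm), NiCl2(PPh3)2 (10 mol %), PPh3 (20 mol %), Mn powder (3 equiv), Et4NI (5 mol %), DMI, 25 °C; then 50 °C
Reagents that add atoms: none
Why: Proposed new method: zerovalent nickel should insert into the C11–Br bond, Mn should reduce the alkenylnickel halide to a monovalent alkenylnickel species that adds to CO2 (C11–C12 bond), and the released carboxylate 30 should displace the C8 mesylate from the rear (O–C8 bond); the closest known reaction types are the nickel-catalysed reductive carboxylation of alkenyl halides with CO2 and the invertive lactonisation of γ-sulfonyloxy carboxylates, which have not been run as one operation. The γ-lactone ring C7–C8–O–C12–C11 closes in the 5-exo-tet mode. C8 is the only stereocentre that changes: the SN2 inversion turns the 8R mesylate, set by the 1,3-anti Evans–Tishchenko step, into the 8S lactone carbon and so gives the trans ring fusion, while C6 and C7 are spectators. The step needs chemoselectivity for C–Br over the secondary mesylate and the hindered allylic ester, which the much faster oxidative addition to alkenyl bromides should secure, and it needs ring closure before any halide exchange at C8, which the anti-periplanar C11–C7–C8–OMs arrangement of the 6,7-syn/7,8-anti series, the high effective molarity of the carboxylate and the low iodide loading should secure. In this way CO2 supplies C12 and both lactone oxygens, and the sensitive α-methylene lactone appears only after all C–C bonds of the carbocycle are in place.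

Step 17
Reactants: 31 silyl-protected lactone
Product: 33 (1(10)E,4E,6R,7R,8S)-15-acetoxy-6-{[(4R)-2,2,4-trimethyl-1,3-dioxolane-4-carbonyl]oxy}germacra-1(10),4,11(13)-trien-12,8-olide, via allylic alcohol 32 (not isolated)
Conditions: HF·pyridine, pyridine, THF, 0 → 25 °C; then Ac2O, DMAP, 0 °C
Reagents that add atoms: acetic anhydride, CC(=O)OC(C)=O
Why: Buffered fluoride should cleave the primary silyl ether without touching acetonide, ester or lactone, and the liberated allylic alcohol 32 is acetylated in the same flask.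

Step 18
Reactants: 33 acetonide-protected acetate
Product: 34 (1(10)E,4E,6R,7R,8S)-15-acetoxy-6-{[(2R)-2,3-dihydroxy-2-methylpropanoyl]oxy}germacra-1(10),4,11(13)-trien-12,8-olide (target)
Conditions: AcOH/H2O (4:1), 40 °C
Reagents that add atoms: none
Why: Mild aqueous acid hydrolyses the isopropylidene acetal, while allylic acetate, ester and α-methylene lactone should be stable and no stereocentre is affected.

**Compound list**

1 | (E)-3-iodo-2-methylprop-2-en-1-ol | OC/C(C)=C/I | starting material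
2 | (E)-3-iodo-2-methylprop-2-en-1-yl methanesulfonate (not isolated) | CS(=O)(=O)OC/C(C)=C/I | intermediate
3 | (E)-[(3-iodo-2-methylprop-2-en-1-yl)sulfonyl]benzene | O=S(=O)(C/C(C)=C/I)c1ccccc1 | intermediate
4 | 4-[(tert-butyldimethylsilyl)oxy]but-2-yn-1-ol | OCC#CCO[Si](C)(C)C(C)(C)C | starting material
5 | sodium alkenylaluminate, cyclic O–Al–C chelate from hydroalumination of 4 (not isolated) | COCCO[Al-]1(OCCOC)OCC=C1CO[Si](C)(C)C(C)(C)C.[Na+] | intermediate
6 | (Z)-4-[(tert-butyldimethylsilyl)oxy]-3-iodobut-2-en-1-ol | I/C(CO[Si](C)(C)C(C)(C)C)=C\CO | intermediate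
7 | potassium vinyltrifluoroborate | C=C[B-](F)(F)F.[K+] | starting material
8 | (E)-3-{[(tert-butyldimethylsilyl)oxy]methyl}penta-2,4-dien-1-ol (vinyl cis to CH2OH) | C=C/C(CO[Si](C)(C)C(C)(C)C)=C\CO | intermediate
9 | (E)-3-{[(tert-butyldimethylsilyl)oxy]methyl}penta-2,4-dienal | C=C/C(CO[Si](C)(C)C(C)(C)C)=C\C=O | intermediate
10 | 3-bromobut-3-enoic acid | C=C(Br)CC(=O)O | starting material
11 | (S)-4-benzyl-1,3-oxazolidin-2-one | O=C1OC[C@H](Cc2ccccc2)N1 | starting material
12 | 3-bromobut-3-enoic pivalic anhydride (not isolated) | C=C(Br)CC(=O)OC(=O)C(C)(C)C | intermediate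
13 | (S)-4-benzyl-3-(3-bromobut-3-enoyl)-1,3-oxazolidin-2-one | C=C(Br)CC(=O)N1[C@@H](Cc2ccccc2)COC1=O | intermediate
14 | Z-dibutylboron enolate of 13 (not isolated) | CCCCB(CCCC)O/C(=C\C(Br)=C)N1[C@@H](Cc2ccccc2)COC1=O | intermediate
15 | (S)-4-benzyl-3-[(2S,3R,4E)-2-(1-bromoethenyl)-5-{[(tert-butyldimethylsilyl)oxy]methyl}-3-hydroxyhepta-4,6-dienoyl]-1,3-oxazolidin-2-one | C=C/C(CO[Si](C)(C)C(C)(C)C)=C\[C@@H](O)[C@H](C(Br)=C)C(=O)N1[C@@H](Cc2ccccc2)COC1=O | intermediate
16 | (2S,3R,4E)-2-(1-bromoethenyl)-5-{[(tert-butyldimethylsilyl)oxy]methyl}-3-hydroxy-N-methoxy-N-methylhepta-4,6-dienamide | C=C/C(CO[Si](C)(C)C(C)(C)C)=C\[C@@H](O)[C@H](C(Br)=C)C(=O)N(C)OC | intermediate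
17 | α-lithiated sulfone from 3 (not isolated) | [Li]C(S(=O)(=O)c1ccccc1)/C(C)=C/I | intermediate
18 | (1E,5S,6R,7E)-5-(1-bromoethenyl)-8-{[(tert-butyldimethylsilyl)oxy]methyl}-6-hydroxy-1-iodo-2-methyl-3-(phenylsulfonyl)deca-1,7,9-trien-4-one (C3 epimers) | C=C/C(CO[Si](C)(C)C(C)(C)C)=C\[C@@H](O)[C@H](C(Br)=C)C(=O)C(/C(C)=C/I)S(=O)(=O)c1ccccc1 | intermediate
19 | (1E,5S,6R,7E)-5-(1-bromoethenyl)-8-{[(tert-butyldimethylsilyl)oxy]methyl}-6-hydroxy-1-iodo-2-methyldeca-1,7,9-trien-4-one | C=C/C(CO[Si](C)(C)C(C)(C)C)=C\[C@@H](O)[C@H](C(Br)=C)C(=O)C/C(C)=C/I | intermediate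
20 | (S)-3-bromo-2-hydroxy-2-methylpropanoic acid | OC(=O)[C@](C)(O)CBr | starting material
21 | sodium (R)-2-methyloxirane-2-carboxylate (not isolated) | [Na+].[O-]C(=O)[C@]1(C)OC1 | intermediate
22 | (R)-2,3-dihydroxy-2-methylpropanoic acid | OC(=O)[C@](C)(O)CO | intermediate
23 | methyl (R)-2,2,4-trimethyl-1,3-dioxolane-4-carboxylate | COC(=O)[C@]1(C)OC(C)(C)OC1 | intermediate
24 | (R)-2,2,4-trimethyl-1,3-dioxolane-4-carbaldehyde | O=C[C@]1(C)OC(C)(C)OC1 | intermediate
25 | (1E,4R,5R,6R,7E)-5-(1-bromoethenyl)-8-{[(tert-butyldimethylsilyl)oxy]methyl}-4-hydroxy-1-iodo-2-methyldeca-1,7,9-trien-6-yl (4R)-2,2,4-trimethyl-1,3-dioxolane-4-carboxylate | C=C/C(CO[Si](C)(C)C(C)(C)C)=C\[C@@H](OC(=O)[C@]1(C)OC(C)(C)OC1)[C@H](C(Br)=C)[C@H](O)C/C(C)=C/I | intermediate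
26 | (1E,4R,5S,6R,7E)-5-(1-bromoethenyl)-8-{[(tert-butyldimethylsilyl)oxy]methyl}-1-iodo-2-methyl-4-[(methylsulfonyl)oxy]deca-1,7,9-trien-6-yl (4R)-2,2,4-trimethyl-1,3-dioxolane-4-carboxylate | C=C/C(CO[Si](C)(C)C(C)(C)C)=C\[C@@H](OC(=O)[C@]1(C)OC(C)(C)OC1)[C@H](C(Br)=C)[C@H](OS(C)(=O)=O)C/C(C)=C/I | intermediate
27 | B-alkyl-9-BBN from hydroboration of the C2=C3 bond of 26, boron on C2 (not isolated) | C1CCC2CCCC1B2CC/C(CO[Si](C)(C)C(C)(C)C)=C\[C@@H](OC(=O)[C@]3(C)OC(C)(C)OC3)[C@H](C(Br)=C)[C@H](OS(C)(=O)=O)C/C(C)=C/I | intermediate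
28 | (1(10)E,4E,6R,7S,8R)-11-bromo-15-[(tert-butyldimethylsilyl)oxy]-8-[(methylsulfonyl)oxy]-12-norgermacra-1(10),4,11(13)-trien-6-yl (4R)-2,2,4-trimethyl-1,3-dioxolane-4-carboxylate | CS(=O)(=O)O[C@@H]1C/C(C)=C/CC/C(CO[Si](C)(C)C(C)(C)C)=C\[C@@H](OC(=O)[C@]2(C)OC(C)(C)OC2)[C@@H]1C(Br)=C | intermediate
29 | carbon dioxide | O=C=O | starting material
30 | C12 carboxylate of 28 (Br replaced by CO2−; manganese salt, drawn as the anion; not isolated) | CS(=O)(=O)O[C@@H]1C/C(C)=C/CC/C(CO[Si](C)(C)C(C)(C)C)=C\[C@@H](OC(=O)[C@]2(C)OC(C)(C)OC2)[C@@H]1C(=C)C(=O)[O-] | intermediate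
31 | (1(10)E,4E,6R,7R,8S)-15-[(tert-butyldimethylsilyl)oxy]-6-{[(4R)-2,2,4-trimethyl-1,3-dioxolane-4-carbonyl]oxy}germacra-1(10),4,11(13)-trien-12,8-olide | C=C1C(=O)O[C@H]2C/C(C)=C/CC/C(CO[Si](C)(C)C(C)(C)C)=C\[C@@H](OC(=O)[C@]3(C)OC(C)(C)OC3)[C@H]12 | intermediate
32 | (1(10)E,4E,6R,7R,8S)-15-hydroxy-6-{[(4R)-2,2,4-trimethyl-1,3-dioxolane-4-carbonyl]oxy}germacra-1(10),4,11(13)-trien-12,8-olide (not isolated) | C=C1C(=O)O[C@H]2C/C(C)=C/CC/C(CO)=C\[C@@H](OC(=O)[C@]3(C)OC(C)(C)OC3)[C@H]12 | intermediate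
33 | (1(10)E,4E,6R,7R,8S)-15-acetoxy-6-{[(4R)-2,2,4-trimethyl-1,3-dioxolane-4-carbonyl]oxy}germacra-1(10),4,11(13)-trien-12,8-olide | C=C1C(=O)O[C@H]2C/C(C)=C/CC/C(COC(C)=O)=C\[C@@H](OC(=O)[C@]3(C)OC(C)(C)OC3)[C@H]12 | intermediate
34 | (1(10)E,4E,6R,7R,8S)-15-acetoxy-6-{[(2R)-2,3-dihydroxy-2-methylpropanoyl]oxy}germacra-1(10),4,11(13)-trien-12,8-olide | C=C1C(=O)O[C@H]2C/C(C)=C/CC/C(COC(C)=O)=C\[C@@H](OC(=O)[C@](C)(O)CO)[C@H]12 | target

**Step count and risks**

Total step count: 18. Longest linear sequence: 13 steps (steps 2, 3, 4, 6, 7, 8, 9, 13, 14, 15, 16, 17, 18; from 4 to 34).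

Most likely to fail, first: step 16 (bears the label). The alkenylnickel intermediate may be protonated instead of carboxylated, nickel may also activate the mesylate or the allylic ester, and halide exchange at C8 before ring closure would erode the inversion. The fallback uses known chemistry in two operations and sets out from 28. Palladium-catalysed alkoxycarbonylation of the alkenyl bromide [Pd(OAc)2, Xantphos, CO (1 atm), Et3N, 2-(trimethylsilyl)ethanol, toluene, 70 °C] should give the 2-(trimethylsilyl)ethyl acrylate F1. Bu4NF in THF then frees the carboxylate, which closes the lactone at C8 with the same SN2 inversion, and also removes the silyl ether at O15. The route is rejoined at 32, which is acetylated as in step 17 to give 33.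

Second: step 15. Intermolecular coupling (oligomerisation) or protodeboronation may outrun closure of the strained ten-membered ring, and the hydroboration may not fully spare the bromoalkene. The fallback moves the ring closure from C1–C2 to C8–C9 and sets out from 8, 3 and 13.
- Hydroboration of 8 with 9-BBN and intermolecular B-alkyl Suzuki–Miyaura coupling with 3 should give the sulfonyl dienol F2, and MnO2 oxidation the enal F3.
- Evans syn-aldol reaction of 13 with F3 (conditions of step 6) should give the aldol imide F4, and transamination (conditions of step 7) the Weinreb amide F5.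
- Deprotonation of the allyl sulfone with LiN(SiMe3)2 (3 equiv, THF, 1 mM, −78 → 0 °C) should close the ring by intramolecular acylation to the macrocyclic β-keto sulfone F6, which SmI2 desulfonylates to the macrocyclic β-hydroxy ketone F7.
- Evans–Tishchenko reduction with 24 then gives the macrocyclic alcohol F8, and mesylation rejoins the route at 28.

Third: step 13. Hemiacetal formation or hydride transfer may be slow with the α-quaternary aldehyde, so that retro-aldol cleavage or dehydration of 19 takes over. The fallback separates acylation from reduction and sets out from 19 and 23. Saponification of 23 (LiOH, THF/H2O) gives the acetonide acid F9. Esterification of 19 with F9 (2,4,6-trichlorobenzoyl chloride, Et3N, DMAP, toluene, 0 °C) gives the β-acyloxy ketone F10. Reagent-controlled reduction with (S)-2-methyl-CBS-oxazaborolidine and catecholborane at −40 °C, with the branched C7 as the large group, should give the 8R alcohol and rejoin the route at 25.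

**Further compounds**

F1 | step 16 | 2-(trimethylsilyl)ethyl ester of the C12 acid derived from 28 (Br replaced by CO2CH2CH2SiMe3) | CS(=O)(=O)O[C@@H]1C/C(C)=C/CC/C(CO[Si](C)(C)C(C)(C)C)=C\[C@@H](OC(=O)[C@]2(C)OC(C)(C)OC2)[C@@H]1C(=C)C(=O)OCC[Si](C)(C)C
F2 | step 15 | (2E,6E)-3-{[(tert-butyldimethylsilyl)oxy]methyl}-7-methyl-8-(phenylsulfonyl)octa-2,6-dien-1-ol | OC/C=C(CO[Si](C)(C)C(C)(C)C)\CC/C=C(C)/CS(=O)(=O)c1ccccc1
F3 | step 15 | (2E,6E)-3-{[(tert-butyldimethylsilyl)oxy]methyl}-7-methyl-8-(phenylsulfonyl)octa-2,6-dienal | O=C/C=C(CO[Si](C)(C)C(C)(C)C)\CC/C=C(C)/CS(=O)(=O)c1ccccc1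
F4 | step 15 | (S)-4-benzyl-3-[(2S,3R,4E,8E)-2-(1-bromoethenyl)-5-{[(tert-butyldimethylsilyl)oxy]methyl}-3-hydroxy-9-methyl-10-(phenylsulfonyl)deca-4,8-dienoyl]-1,3-oxazolidin-2-one | O=S(=O)(c1ccccc1)C/C(C)=C/CC/C(CO[Si](C)(C)C(C)(C)C)=C\[C@@H](O)[C@H](C(Br)=C)C(=O)N1[C@@H](Cc2ccccc2)COC1=O
F5 | step 15 | (2S,3R,4E,8E)-2-(1-bromoethenyl)-5-{[(tert-butyldimethylsilyl)oxy]methyl}-3-hydroxy-N-methoxy-N-methyl-9-methyl-10-(phenylsulfonyl)deca-4,8-dienamide | O=S(=O)(c1ccccc1)C/C(C)=C/CC/C(CO[Si](C)(C)C(C)(C)C)=C\[C@@H](O)[C@H](C(Br)=C)C(=O)N(C)OC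
F6 | step 15 | (1(10)E,4E,6R,7S)-11-bromo-15-[(tert-butyldimethylsilyl)oxy]-6-hydroxy-9-(phenylsulfonyl)-12-norgermacra-1(10),4,11(13)-trien-8-one (C9 epimers) | O=C1C(S(=O)(=O)c2ccccc2)/C(C)=C/CC/C(CO[Si](C)(C)C(C)(C)C)=C\[C@@H](O)[C@@H]1C(Br)=C
F7 | step 15 | (1(10)E,4E,6R,7S)-11-bromo-15-[(tert-butyldimethylsilyl)oxy]-6-hydroxy-12-norgermacra-1(10),4,11(13)-trien-8-one | O=C1C/C(C)=C/CC/C(CO[Si](C)(C)C(C)(C)C)=C\[C@@H](O)[C@@H]1C(Br)=C
F8 | step 15 | (1(10)E,4E,6R,7R,8R)-11-bromo-15-[(tert-butyldimethylsilyl)oxy]-8-hydroxy-12-norgermacra-1(10),4,11(13)-trien-6-yl (4R)-2,2,4-trimethyl-1,3-dioxolane-4-carboxylate | O[C@@H]1C/C(C)=C/CC/C(CO[Si](C)(C)C(C)(C)C)=C\[C@@H](OC(=O)[C@]2(C)OC(C)(C)OC2)[C@@H]1C(Br)=C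
F9 | step 13 | (R)-2,2,4-trimethyl-1,3-dioxolane-4-carboxylic acid | OC(=O)[C@]1(C)OC(C)(C)OC1
F10 | step 13 | (1E,5S,6R,7E)-5-(1-bromoethenyl)-8-{[(tert-butyldimethylsilyl)oxy]methyl}-1-iodo-2-methyl-4-oxodeca-1,7,9-trien-6-yl (4R)-2,2,4-trimethyl-1,3-dioxolane-4-carboxylate | C=C/C(CO[Si](C)(C)C(C)(C)C)=C\[C@@H](OC(=O)[C@]1(C)OC(C)(C)OC1)[C@H](C(Br)=C)C(=O)C/C(C)=C/I
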